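## Retrosynthetic overview

1. Target 40 ← hexamethyl ether 39 by demethylation; ring D (the dihydrofuran fused to rings A and C) ← Rh-carbene insertion of a diazo group at C5 of ring C into the benzylic C–H of the 4-methoxybenzyl ether on ring A, then acid epimerisation to trans.
2. Ring C (seven-membered) ← σ-bond insertion of the 6,7-aryne of the finished ring B/E dihydrobenzofuran into the C1–C2 bond of a ring A 2-oxoindane-1-carboxylate. This forms the ring B C7–C10(acyl) bond and the ring B C6–C5(methine) bond at once.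
3. Enabling feature: these two bonds end on adjacent carbons C6 and C7 of ring B, and C7 is ortho to the ring E oxygen O1. The aryne is therefore polarised like a 3-alkoxybenzyne (enolate carbon to C6, acyl to C7), and the other five atoms of ring C can be delivered as a strained five-membered keto ester.
4. Aryne precursor 19 ← enantioselective Rh-carbene C–H insertion (ring E), acid epimerisation, carbamate-directed C7 silylation, triflation. Indanone 26 ← Rh-carbenoid aromatic substitution of a diazo β-keto ester from a symmetric 3,5-dioxygenated phenylacetate.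
5. Order of ring formation: E (step 6), temporary five-membered ring on A (step 15), C (step 16), D (step 21).

Key step: step 16

Notation: ring A is the benzene ring that carries the alkene carbon C11; ring B is the benzene ring of the dihydrobenzofuran that bears the 3,5-dihydroxyphenyl group. The ring B/E unit has benzofuran locants (O1, C2, C3, C3a, C4–C7, C7a). Ring C is numbered as in 5H-dibenzo[a,d]cycloheptene: C5 is the methine between rings A and B (also C3 of ring D), C10 is bonded to ring B, C11 to ring A.

Catalyst: in step 6, Rh2(PTAD)4, dirhodium tetrakis[(1-adamantyl)(phthalimido)acetate], is defined as the enantiomer that gives the (3R) ring E product. Ring D has the opposite absolute sense, so step 21 uses the enantiomer that gives the (5S) product.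

## Route

Step 1
Reactants: 1 phloroglucinol; 2 3,5-dimethoxybenzonitrile
Product: 4 (3,5-dimethoxyphenyl)(2,4,6-trihydroxyphenyl)methanone, via ketiminium chloride 3 (not isolated)
Conditions: ZnCl2, HCl (g), Et2O, 0 °C; then H2O, 100 °C
Reagents that add atoms: water, O
Why: Hoesch acylation of the symmetric, highly nucleophilic triphenol by the nitrilium species gives one ketiminium salt, which water hydrolyses to the ketone; no regiochemical issue.

Step 2
Reactants: 4
Product: 5 [2,6-dihydroxy-4-(methoxymethoxy)phenyl](3,5-dimethoxyphenyl)methanone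
Conditions: MeOCH2Cl (1.05 equiv), i-Pr2NEt, THF, 0 °C
Reagents that add atoms: chloromethyl methyl ether, COCCl
Why: O-alkylation should be selective for the para hydroxyl, since the two ortho hydroxyls are hydrogen-bonded to the ketone and much less nucleophilic.

Step 3
Reactants: 5; 6 4-methoxybenzyl chloride
Product: 7 {2-hydroxy-6-[(4-methoxybenzyl)oxy]-4-(methoxymethoxy)phenyl}(3,5-dimethoxyphenyl)methanone
Conditions: K2CO3, acetone, 50 °C (1.05 equiv of 6)
Reagents that add atoms: none
Why: Williamson etherification of one of two equivalent chelated phenols; the remaining phenol is more strongly chelated, which should stop the reaction at the mono-ether.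

Step 4
Reactants: 7
Product: 8 {2-methoxy-6-[(4-methoxybenzyl)oxy]-4-(methoxymethoxy)phenyl}(3,5-dimethoxyphenyl)methanone
Conditions: MeI, K2CO3, DMF, 40 °C
Reagents that add atoms: iodomethane, CI
Why: Williamson methylation of the last, chelated phenol under slightly forcing conditions; it places a group without reactive C–H next to the future carbene.

Step 5
Reactants: 8
Product: 9 hydrazone of ketone 8
Conditions: N2H4·H2O (excess), AcOH (cat.), n-BuOH, 110 °C
Reagents that add atoms: hydrazine (used as hydrate), NN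
Why: Condensation of a doubly ortho-substituted benzophenone with the small α-effect nucleophile hydrazine under forcing conditions; acetal and benzyl ethers tolerate it.

Step 6
Reactants: 9
Product: 11 (2S,3R)-3-(3,5-dimethoxyphenyl)-4-methoxy-6-(methoxymethoxy)-2-(4-methoxyphenyl)-2,3-dihydrobenzofuran (cis), via diaryldiazomethane 10 (not isolated)
Conditions: MnO2, CH2Cl2, 0 °C, filter; then Rh2(PTAD)4 (1 mol %; catalyst enantiomer chosen for the 3R product), CH2Cl2, 0 °C → rt
Reagents that add atoms: none
Why: MnO2 dehydrogenates the hydrazone to the diazo compound, whose donor/donor rhodium carbene undergoes 1,5 C–H insertion into the benzylic C–H of the ortho 4-methoxybenzyl ether to close ring E; the chiral carboxylate ligands should set C3 as (R) and give the cis isomer as in the parent benzyl aryl ether class, and the OCH3 group offers only unreactive primary C–H.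

Step 7
Reactants: 11
Product: 12 (2R,3R)-3-(3,5-dimethoxyphenyl)-4-methoxy-2-(4-methoxyphenyl)-2,3-dihydrobenzofuran-6-ol (trans)
Conditions: HCl (3 M in MeOH), CH2Cl2, 40 °C
Reagents that add atoms: none
Why: Acid removes the methoxymethyl group as dimethoxymethane and reversibly ionises the C2–O1 bond to a 4-methoxybenzylic cation; reclosure should give the thermodynamically favoured trans isomer, so C2 follows C3, which is not touched.

Step 8
Reactants: 12
Product: 13 (2R,3R)-3-(3,5-dimethoxyphenyl)-4-methoxy-2-(4-methoxyphenyl)-2,3-dihydrobenzofuran-6-yl N-isopropylcarbamate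
Conditions: i-PrNCO, Et3N (cat.), CH2Cl2, rt
Reagents that add atoms: isopropyl isocyanate, CC(C)N=C=O
Why: Addition of the phenol to the isocyanate installs a directing group for ortho-metalation that is later removable under mild base.

Step 9
Reactants: 13
Product: 17 (2R,3R)-3-(3,5-dimethoxyphenyl)-4-methoxy-2-(4-methoxyphenyl)-7-(trimethylsilyl)-2,3-dihydrobenzofuran-6-yl N-isopropylcarbamate, via N-silyl carbamate 14 (not isolated), via aryllithium 15 (not isolated), via bis-silyl carbamate 16 (not isolated)
Conditions: TBSOTf, TMEDA, Et2O, 0 °C → rt; n-BuLi, TMEDA, −78 °C; Me3SiCl, −78 °C → rt; aq NaHSO4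
Reagents that add atoms: chlorotrimethylsilane, C[Si](C)(C)Cl
Why: In situ N-silylation masks the N–H, and carbamate-directed ortho-lithiation should occur at C7, which lies between the carbamate and the tied-back ring oxygen with its exposed in-plane lone pair; C5 is shielded by the methyl of the C4 methoxy group, which the C3 substituent forces toward C5; silyl quench and hydrolytic loss of the N-silyl group follow.

Step 10
Reactants: 17
Product: 19 (2R,3R)-3-(3,5-dimethoxyphenyl)-4-methoxy-2-(4-methoxyphenyl)-7-(trimethylsilyl)-2,3-dihydrobenzofuran-6-yl trifluoromethanesulfonate, via silyl phenol 18 (not isolated)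
Conditions: Et2NH, DBU, MeCN, 40 °C; then PhNTf2, rt
Reagents that add atoms: N-phenylbis(trifluoromethanesulfonimide), FC(F)(F)S(=O)(=O)N(c1ccccc1)S(=O)(=O)C(F)(F)F
Why: Base-induced elimination of the N-monoalkyl carbamate (isocyanate trapped by diethylamine) frees the phenol, which is triflated in the same pot to the ortho-silylaryl triflate; the aryl–silicon bond survives these conditions.

Step 11
Reactants: 20 methyl 2-(3,5-dihydroxyphenyl)acetate; 6 4-methoxybenzyl chloride
Product: 21 methyl 2-{3,5-bis[(4-methoxybenzyl)oxy]phenyl}acetate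
Conditions: 6 (2.2 equiv in all), K2CO3, n-Bu4NI (cat.), DMF, 60 °C
Reagents that add atoms: 4-methoxybenzyl chloride (the second equivalent of 6), COc1ccc(CCl)cc1
Why: Double Williamson etherification consumes two equivalents of 6, one per phenol, and keeps ring A symmetric; one of the two identical ethers later supplies the O–CH(aryl) carbon of ring D.

Step 12
Reactants: 21
Product: 22 2-{3,5-bis[(4-methoxybenzyl)oxy]phenyl}acetic acid
Conditions: LiOH, THF/MeOH/H2O, rt; then 1 M HCl to pH 3
Reagents that add atoms: lithium hydroxide, [Li+].[OH-]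
Why: Standard saponification of an unhindered methyl ester; the benzyl-type ethers are stable.

Step 13
Reactants: 22
Product: 24 methyl 4-{3,5-bis[(4-methoxybenzyl)oxy]phenyl}-3-oxobutanoate, via acyl imidazolide 23 (not isolated)
Conditions: CDI, THF, rt; then KO2CCH2CO2Me, MgCl2, Et3N, MeCN, rt → 50 °C; aq HCl
Reagents that add atoms: potassium methyl malonate, COC(=O)CC(=O)[O-].[K+]
Why: Masamune–Brooks homologation: the magnesium malonate half-ester is C-acylated by the imidazolide and decarboxylates to the β-keto ester under neutral conditions that spare the acid-labile ethers.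

Step 14
Reactants: 24
Product: 25 methyl 4-{3,5-bis[(4-methoxybenzyl)oxy]phenyl}-2-diazo-3-oxobutanoate
Conditions: 4-AcNHC6H4SO2N3, Et3N, MeCN, 0 °C → rt
Reagents that add atoms: 4-acetamidobenzenesulfonyl azide, CC(=O)Nc1ccc(cc1)S(=O)(=O)N=[N+]=[N-]
Why: Regitz diazo transfer to the doubly activated methylene.

Step 15
Reactants: 25
Product: 26 methyl 5,7-bis[(4-methoxybenzyl)oxy]-2-oxo-2,3-dihydro-1H-indene-1-carboxylate (racemic; largely enolised)
Conditions: Rh2(OAc)4 (1 mol %), CH2Cl2, rt
Reagents that add atoms: none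
Why: The electrophilic rhodium carbenoid undergoes formal aromatic C–H insertion at the ring position ortho to the side chain, which is ortho and para to the two alkoxy groups; both such positions are equivalent, so only one indanone can form, and C1 is a labile, enolised centre.

Step 16
Reactants: 19; 26 (1.5 equiv)
Product: 29 ring C keto ester: methyl 10-oxo-10,11-dihydro-5H-dibenzo[a,d]cycloheptene-5-carboxylate whose ring B carries the (2R,3R) ring E unit of 12 and whose ring A carries two 4-methoxybenzyloxy groups (C5 epimers), via aryne 27 (not isolated), via cyclobutoxide 28 (not isolated)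
Conditions: CsF (2.5 equiv), MeCN, 80 °C
Reagents that add atoms: none
Why: Fluoride removes the silyl group of 19 and triflate leaves to give the 6,7-aryne 27; the cesium enolate of 26 adds through its ester-bearing carbon C1 to C6, the aryl anion formed at C7 closes onto the indanone carbonyl in a 4-exo-trig step to cyclobutoxide 28, and retro-aldol cleavage of the former C1–C2 bond, driven by release of four-ring strain and formation of an ester enolate, expands the five-membered ring to ring C (aryne acyl-alkylation, a σ-bond insertion). The closest known reaction is the CsF-mediated insertion of arynes into the C1–C2 bond of 2-oxoindane-1-carboxylates and other cyclic β-keto esters, which gives dibenzo-fused cycloheptenones. Ring C is thus not closed end to end but arises by 4-exo closure followed by two-carbon ring expansion. The regioselectivity needed, enolate carbon to C6 and acyl to C7, is secured by O1: its inductive effect and the angle distortion from the fused ring E make C6 the electrophilic aryne terminus and place the developing charge at C7 next to oxygen, as in 3-alkoxybenzynes. The chemoselectivity needed, attack of the aryl anion on the ketone and not the ester, follows from the higher electrophilicity of the strained indanone carbonyl. The only new stereocentre, C5, arises by unselective protonation and is left uncontrolled on purpose, since it is planarised in step 19 and set in step 21; C2 and C3 of ring E are not touched.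

Step 17
Reactants: 29; 30 4-methoxyphenylmagnesium bromide
Product: 32 alkene ester: methyl 10-(4-methoxyphenyl)-5H-dibenzo[a,d]cycloheptene-5-carboxylate with the ring A and ring B/E substituents of 29 (C5 epimers), via tertiary carbinol 31 (not isolated)
Conditions: CeCl3, THF, −78 → 0 °C; aq NH4Cl; then PPTS (cat.), PhMe, 60 °C
Reagents that add atoms: none
Why: The weakly basic organocerium reagent adds to the enolisable ketone in preference to the hindered ester; the tertiary, doubly benzylic carbinol loses water by an E1 path under mild acid, and only C11 carries β-hydrogens, so only the C10=C11 alkene can form.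

Step 18
Reactants: 32
Product: 33 alkene acid: the C5 carboxylic acid corresponding to ester 32
Conditions: LiOH, THF/MeOH/H2O, 60 °C; then 1 M HCl
Reagents that add atoms: lithium hydroxide, [Li+].[OH-]
Why: Saponification of the hindered diarylacetate; no other base-labile group is present and the C5 configuration is irrelevant here.

Step 19
Reactants: 33
Product: 35 ring C ketone: 10-(4-methoxyphenyl)-5H-dibenzo[a,d]cyclohepten-5-one with the ring A and ring B/E substituents of 29, via hydroperoxy acid 34 (not isolated)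
Conditions: LiN(i-Pr)2 (2.2 equiv), THF, −78 → 0 °C; O2, −78 °C; then 1 M HCl, rt
Reagents that add atoms: dioxygen, O=O
Why: Autoxidation of the carboxylate dianion gives the α-hydroperoxy acid, which loses carbon dioxide and water on acidification (oxidative decarboxylation of a disubstituted acetic acid) to the diaryl ketone; this erases the uncontrolled C5 centre and gives the carbene precursor site.

Step 20
Reactants: 35
Product: 36 hydrazone of ketone 35
Conditions: N2H4·H2O, AcOH (cat.), EtOH, 80 °C, argon
Reagents that add atoms: hydrazine (used as hydrate), NN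
Why: Hydrazone formation at a dibenzosuberenone-type carbonyl with one ortho alkoxy group; air is excluded to avoid diimide reduction of the alkene.

Step 21
Reactants: 36
Product: 38 cis ring D compound: 39 with (5S) and (R) at the O–CH(aryl) carbon of ring D and with the ring A 4-methoxybenzyl ether still in place, via diazo compound 37 (not isolated)
Conditions: MnO2, CH2Cl2, 0 °C, filter; then Rh2(PTAD)4 (2 mol %) of the handedness that delivers (5S)-38, CH2Cl2, 0 °C → rt
Reagents that add atoms: none
Why: The donor/donor rhodium carbene at C5 inserts into the benzylic C–H of the 4-methoxybenzyl ether on the adjacent ring A carbon (1,5-insertion) to close ring D; the chiral catalyst should set C5 as (S) independently of the remote ring E centres and give the cis isomer; transannular addition to the C10=C11 alkene would need two fused four-membered rings and is not expected.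

Step 22
Reactants: 38
Product: 39 hexamethyl ether: target skeleton with rings D and E both trans, (5S) and (S) at the O–CH(aryl) carbon of ring D, (2R,3R) in ring E, free phenol on ring A and six methyl ethers
Conditions: CF3CO2H, C6HMe5, CH2Cl2, 0 °C
Reagents that add atoms: none
Why: Acid reversibly ionises the O–CH(aryl) bond of ring D to a 4-methoxybenzylic cation, and reclosure should give the trans isomer while C5 is untouched; the same acid cleaves the remaining 4-methoxybenzyl ether, whose cation is trapped by pentamethylbenzene; ring E is already trans and can only return to trans.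

Step 23
Reactants: 39
Product: 40 target compound CNP0325907.1
Conditions: BBr3 (excess), CH2Cl2, −78 °C → rt; MeOH, then H2O
Reagents that add atoms: none
Why: Lewis-acid cleavage of the six aryl methyl ethers; any ionisation of the benzylic C–O bonds of rings D and E is reversible and should return the trans rings, so no stereocentre is changed.

## Compound list

1 | phloroglucinol | Oc1cc(O)cc(O)c1 | starting material
2 | 3,5-dimethoxybenzonitrile | COc1cc(cc(OC)c1)C#N | starting material
3 | (3,5-dimethoxyphenyl)(2,4,6-trihydroxyphenyl)methaniminium chloride | COc1cc(cc(OC)c1)C(=[NH2+])c1c(O)cc(O)cc1O.[Cl-] | intermediate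
4 | (3,5-dimethoxyphenyl)(2,4,6-trihydroxyphenyl)methanone | COc1cc(cc(OC)c1)C(=O)c1c(O)cc(O)cc1O | intermediate
5 | [2,6-dihydroxy-4-(methoxymethoxy)phenyl](3,5-dimethoxyphenyl)methanone | COCOc1cc(O)c(C(=O)c2cc(OC)cc(OC)c2)c(O)c1 | intermediate
6 | 4-methoxybenzyl chloride | COc1ccc(CCl)cc1 | starting material
7 | {2-hydroxy-6-[(4-methoxybenzyl)oxy]-4-(methoxymethoxy)phenyl}(3,5-dimethoxyphenyl)methanone | COCOc1cc(O)c(C(=O)c2cc(OC)cc(OC)c2)c(OCc2ccc(OC)cc2)c1 | intermediate
8 | {2-methoxy-6-[(4-methoxybenzyl)oxy]-4-(methoxymethoxy)phenyl}(3,5-dimethoxyphenyl)methanone | COCOc1cc(OC)c(C(=O)c2cc(OC)cc(OC)c2)c(OCc2ccc(OC)cc2)c1 | intermediate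
9 | hydrazone of 8 | COCOc1cc(OC)c(C(=NN)c2cc(OC)cc(OC)c2)c(OCc2ccc(OC)cc2)c1 | intermediate
10 | diaryldiazomethane from 9 | COCOc1cc(OC)c(C(=[N+]=[N-])c2cc(OC)cc(OC)c2)c(OCc2ccc(OC)cc2)c1 | intermediate
11 | (2S,3R)-3-(3,5-dimethoxyphenyl)-4-methoxy-6-(methoxymethoxy)-2-(4-methoxyphenyl)-2,3-dihydrobenzofuran (cis) | COc1cc(OCOC)cc2O[C@H](c3ccc(OC)cc3)[C@H](c3cc(OC)cc(OC)c3)c12 | intermediate
12 | (2R,3R)-3-(3,5-dimethoxyphenyl)-4-methoxy-2-(4-methoxyphenyl)-2,3-dihydrobenzofuran-6-ol (trans) | COc1cc(O)cc2O[C@@H](c3ccc(OC)cc3)[C@H](c3cc(OC)cc(OC)c3)c12 | intermediate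
13 | N-isopropylcarbamate of 12 | COc1cc(OC(=O)NC(C)C)cc2O[C@@H](c3ccc(OC)cc3)[C@H](c3cc(OC)cc(OC)c3)c12 | intermediate
14 | N-(tert-butyldimethylsilyl) carbamate of 13 | COc1cc(OC(=O)N(C(C)C)[Si](C)(C)C(C)(C)C)cc2O[C@@H](c3ccc(OC)cc3)[C@H](c3cc(OC)cc(OC)c3)c12 | intermediate
15 | 7-lithio derivative of 14 | COc1cc(OC(=O)N(C(C)C)[Si](C)(C)C(C)(C)C)c([Li])c2O[C@@H](c3ccc(OC)cc3)[C@H](c3cc(OC)cc(OC)c3)c12 | intermediate
16 | 7-(trimethylsilyl) derivative of 14 | COc1cc(OC(=O)N(C(C)C)[Si](C)(C)C(C)(C)C)c([Si](C)(C)C)c2O[C@@H](c3ccc(OC)cc3)[C@H](c3cc(OC)cc(OC)c3)c12 | intermediate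
17 | 7-(trimethylsilyl) derivative of carbamate 13 | COc1cc(OC(=O)NC(C)C)c([Si](C)(C)C)c2O[C@@H](c3ccc(OC)cc3)[C@H](c3cc(OC)cc(OC)c3)c12 | intermediate
18 | (2R,3R)-3-(3,5-dimethoxyphenyl)-4-methoxy-2-(4-methoxyphenyl)-7-(trimethylsilyl)-2,3-dihydrobenzofuran-6-ol | COc1cc(O)c([Si](C)(C)C)c2O[C@@H](c3ccc(OC)cc3)[C@H](c3cc(OC)cc(OC)c3)c12 | intermediate
19 | (2R,3R)-3-(3,5-dimethoxyphenyl)-4-methoxy-2-(4-methoxyphenyl)-7-(trimethylsilyl)-2,3-dihydrobenzofuran-6-yl trifluoromethanesulfonate | COc1cc(OS(=O)(=O)C(F)(F)F)c([Si](C)(C)C)c2O[C@@H](c3ccc(OC)cc3)[C@H](c3cc(OC)cc(OC)c3)c12 | intermediate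
20 | methyl 2-(3,5-dihydroxyphenyl)acetate | COC(=O)Cc1cc(O)cc(O)c1 | starting material
21 | methyl 2-{3,5-bis[(4-methoxybenzyl)oxy]phenyl}acetate | COC(=O)Cc1cc(OCc2ccc(OC)cc2)cc(OCc2ccc(OC)cc2)c1 | intermediate
22 | 2-{3,5-bis[(4-methoxybenzyl)oxy]phenyl}acetic acid | OC(=O)Cc1cc(OCc2ccc(OC)cc2)cc(OCc2ccc(OC)cc2)c1 | intermediate
23 | 1-acylimidazole of 22 | O=C(Cc1cc(OCc2ccc(OC)cc2)cc(OCc2ccc(OC)cc2)c1)n1ccnc1 | intermediate
24 | methyl 4-{3,5-bis[(4-methoxybenzyl)oxy]phenyl}-3-oxobutanoate | COC(=O)CC(=O)Cc1cc(OCc2ccc(OC)cc2)cc(OCc2ccc(OC)cc2)c1 | intermediate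
25 | methyl 4-{3,5-bis[(4-methoxybenzyl)oxy]phenyl}-2-diazo-3-oxobutanoate | COC(=O)C(=[N+]=[N-])C(=O)Cc1cc(OCc2ccc(OC)cc2)cc(OCc2ccc(OC)cc2)c1 | intermediate
26 | methyl 5,7-bis[(4-methoxybenzyl)oxy]-2-oxo-2,3-dihydro-1H-indene-1-carboxylate (racemic) | COC(=O)C1C(=O)Cc2cc(OCc3ccc(OC)cc3)cc(OCc3ccc(OC)cc3)c12 | intermediate
27 | (2R,3R)-6,7-didehydro-3-(3,5-dimethoxyphenyl)-4-methoxy-2-(4-methoxyphenyl)-2,3-dihydrobenzofuran (aryne) | COC1=CC#CC=2O[C@@H](c3ccc(OC)cc3)[C@H](c3cc(OC)cc(OC)c3)C1=2 | intermediate
28 | cesium benzocyclobutenoxide adduct of 27 and 26 | COc1cc2c(c3O[C@@H](c4ccc(OC)cc4)[C@H](c4cc(OC)cc(OC)c4)c13)C4([O-])Cc5cc(OCc6ccc(OC)cc6)cc(OCc6ccc(OC)cc6)c5C24C(=O)OC.[Cs+] | intermediate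
29 | ring C keto ester (C5 CO2Me, C10 ketone, C11 CH2; C5 epimers) | COc1cc2c(c3O[C@@H](c4ccc(OC)cc4)[C@H](c4cc(OC)cc(OC)c4)c13)C(=O)Cc1cc(OCc4ccc(OC)cc4)cc(OCc4ccc(OC)cc4)c1C2C(=O)OC | intermediate
30 | 4-methoxyphenylmagnesium bromide | COc1ccc([Mg]Br)cc1 | starting material
31 | C10 tertiary carbinol from 29 (diastereomer mixture) | COc1cc2c(c3O[C@@H](c4ccc(OC)cc4)[C@H](c4cc(OC)cc(OC)c4)c13)C(O)(c1ccc(OC)cc1)Cc1cc(OCc4ccc(OC)cc4)cc(OCc4ccc(OC)cc4)c1C2C(=O)OC | intermediate
32 | alkene ester (C10 aryl, C10=C11, C5 CO2Me; C5 epimers) | COc1cc2c(c3O[C@@H](c4ccc(OC)cc4)[C@H](c4cc(OC)cc(OC)c4)c13)C(c1ccc(OC)cc1)=Cc1cc(OCc4ccc(OC)cc4)cc(OCc4ccc(OC)cc4)c1C2C(=O)OC | intermediate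
33 | alkene acid (C5 CO2H; C5 epimers) | COc1cc2c(c3O[C@@H](c4ccc(OC)cc4)[C@H](c4cc(OC)cc(OC)c4)c13)C(c1ccc(OC)cc1)=Cc1cc(OCc4ccc(OC)cc4)cc(OCc4ccc(OC)cc4)c1C2C(O)=O | intermediate
34 | C5 hydroperoxy acid from 33 | COc1cc2c(c3O[C@@H](c4ccc(OC)cc4)[C@H](c4cc(OC)cc(OC)c4)c13)C(c1ccc(OC)cc1)=Cc1cc(OCc4ccc(OC)cc4)cc(OCc4ccc(OC)cc4)c1C2(OO)C(O)=O | intermediate
35 | ring C ketone (C5 ketone) | COc1cc2c(c3O[C@@H](c4ccc(OC)cc4)[C@H](c4cc(OC)cc(OC)c4)c13)C(c1ccc(OC)cc1)=Cc1cc(OCc4ccc(OC)cc4)cc(OCc4ccc(OC)cc4)c1C2=O | intermediate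
36 | hydrazone of 35 | COc1cc2c(c3O[C@@H](c4ccc(OC)cc4)[C@H](c4cc(OC)cc(OC)c4)c13)C(c1ccc(OC)cc1)=Cc1cc(OCc4ccc(OC)cc4)cc(OCc4ccc(OC)cc4)c1C2=NN | intermediate
37 | C5 diazo compound from 36 | COc1cc2c(c3O[C@@H](c4ccc(OC)cc4)[C@H](c4cc(OC)cc(OC)c4)c13)C(c1ccc(OC)cc1)=Cc1cc(OCc4ccc(OC)cc4)cc(OCc4ccc(OC)cc4)c1C2=[N+]=[N-] | intermediate
38 | cis ring D insertion product (ring D: 5S and R at O–CH; ring E: 2R,3R; ring A 4-methoxybenzyl ether) | COc1ccc(C2=Cc3cc(OCc6ccc(OC)cc6)cc4c3[C@H](c3cc(OC)c5c(c32)O[C@@H](c2ccc(OC)cc2)[C@@H]5c2cc(OC)cc(OC)c2)[C@H](c2ccc(OC)cc2)O4)cc1 | intermediate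
39 | hexamethyl ether of the target with free ring A phenol (ring D: 5S and S at O–CH, trans; ring E: 2R,3R, trans) | COc1ccc(C2=Cc3cc(O)cc4c3[C@H](c3cc(OC)c5c(c32)O[C@@H](c2ccc(OC)cc2)[C@@H]5c2cc(OC)cc(OC)c2)[C@@H](c2ccc(OC)cc2)O4)cc1 | intermediate
40 | CNP0325907.1 | Oc1ccc(C2=Cc3cc(O)cc4c3[C@H](c3cc(O)c5c(c32)O[C@@H](c2ccc(O)cc2)[C@@H]5c2cc(O)cc(O)c2)[C@@H](c2ccc(O)cc2)O4)cc1 | target

## Step count and risk

Total step count: 23. Longest linear sequence: 18 steps (steps 1–10, then 16–23).

Three steps most likely to fail: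

Step 21. The carbene at C5 sits in a tub-shaped seven-membered ring, so the catalyst may discriminate its two faces poorly and give low control at C5, or the hindered diazo compound may divert to azine or carbene dimer before insertion. The fallback gives up catalyst control of ring D and uses a cation cyclisation with separation. It sets out from 32: reduction with i-Bu2AlH (CH2Cl2, −78 °C) should give the C5 aldehyde F1, and addition of 30 (THF, −78 °C) the 4-methoxyphenyl carbinol F2 as a diastereomer mixture. CF3CO2H with pentamethylbenzene in CH2Cl2 then cleaves both 4-methoxybenzyl ethers and ionises the carbinol, and the freed ring A phenol next to C5 traps the 4-methoxybenzylic cation to close ring D trans. This gives 39 together with the ring D diastereomer F3, which differ in their relation to the fixed ring E centres and are separated by chromatography. The route is rejoined at 39.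

Step 16. The hindered, fully enolised keto ester may add slowly, so that the aryne is consumed by self-reaction, or the aryl anion may be protonated before the 4-exo closure, which stops at simple α-arylation. The fallback changes the aryne source and the regime to an aprotic, low-temperature arynic condensation with a preformed enolate. It sets out from aryllithium 15 (made from 13 as in step 9): quenching with iodine gives the N-silyl 7-iodo carbamate F4 and, after aqueous work-up, the 7-iodo carbamate F5. Et2NH and DBU in MeCN then free the 7-iodo phenol F6, which PhNTf2 converts to the 7-iodo triflate F7. F7 and the sodium enolate of 26 (NaH, THF) are treated with i-PrMgCl·LiCl at −78 → −20 °C; iodine–magnesium exchange and loss of triflate generate aryne 27 where no proton source is present, and insertion as in step 16 should follow. The route is rejoined at 29.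

Step 23. Under BBr3 the benzylic C–O bonds of rings D and E ionise and the C10=C11 alkene can be protonated, which may lead to Friedel–Crafts oligomers or ring-opened material before all six ethers are cleaved. The fallback replaces electrophilic ether cleavage by nucleophilic dealkylation under basic conditions: 39 is heated with NaSEt in DMF at 130 °C, where thiolate attacks the methyl groups and the product stays as unreactive phenoxides until work-up. It sets out from 39 and comes back at 40; no new compound is made (F0).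

## Further compounds

F1 | step 21 | C5 aldehyde from 32 (C5 epimers) | COc1cc2c(c3O[C@@H](c4ccc(OC)cc4)[C@H](c4cc(OC)cc(OC)c4)c13)C(c1ccc(OC)cc1)=Cc1cc(OCc4ccc(OC)cc4)cc(OCc4ccc(OC)cc4)c1C2C=O
F2 | step 21 | C5 (4-methoxyphenyl)hydroxymethyl carbinol (diastereomer mixture) | COc1cc2c(c3O[C@@H](c4ccc(OC)cc4)[C@H](c4cc(OC)cc(OC)c4)c13)C(c1ccc(OC)cc1)=Cc1cc(OCc4ccc(OC)cc4)cc(OCc4ccc(OC)cc4)c1C2C(O)c1ccc(OC)cc1
F3 | step 21 | ring D diastereomer of 39 (5R and R at O–CH, trans) | COc1ccc(C2=Cc3cc(O)cc4c3[C@@H](c3cc(OC)c5c(c32)O[C@@H](c2ccc(OC)cc2)[C@@H]5c2cc(OC)cc(OC)c2)[C@H](c2ccc(OC)cc2)O4)cc1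
F4 | step 16 | N-(tert-butyldimethylsilyl) 7-iodo carbamate | COc1cc(OC(=O)N(C(C)C)[Si](C)(C)C(C)(C)C)c(I)c2O[C@@H](c3ccc(OC)cc3)[C@H](c3cc(OC)cc(OC)c3)c12
F5 | step 16 | 7-iodo N-isopropylcarbamate | COc1cc(OC(=O)NC(C)C)c(I)c2O[C@@H](c3ccc(OC)cc3)[C@H](c3cc(OC)cc(OC)c3)c12
F6 | step 16 | (2R,3R)-3-(3,5-dimethoxyphenyl)-7-iodo-4-methoxy-2-(4-methoxyphenyl)-2,3-dihydrobenzofuran-6-ol | COc1cc(O)c(I)c2O[C@@H](c3ccc(OC)cc3)[C@H](c3cc(OC)cc(OC)c3)c12
F7 | step 16 | 7-iodo-6-triflate of the ring B/E unit | COc1cc(OS(=O)(=O)C(F)(F)F)c(I)c2O[C@@H](c3ccc(OC)cc3)[C@H](c3cc(OC)cc(OC)c3)c12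
F0 | step 23 | none | none
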